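The pitfall in this flask was to read the fate of D off its rates at the start and carry that split through to the end.

    D + Z ⇌ D.Z (K1 = 43 M⁻¹, k1 = 23 M⁻¹ s⁻¹)
    D.Z ⇌ Q + X (K2 = 0.29 M, k2 = 1.5 s⁻¹)
    D + G → D.G (k3 = 230 M⁻¹ s⁻¹)

D 10 mM; Z 1.50 equiv; G 3.00 mM; time 80 s

- why nothing more happens at 80 s, or that something still does (it is still moving / Z has run out first / forward and back rates have come level / all of D has reacted)
- part of the D gone at 80 s
- the Q standing at 80 s, as a percentage of the D charged

- the reaction counts as stopped when no species that holds the D changes by six tenths of a point or more over the second half of the time
- run time (flask): 80 s

At the start G took D twice as fast as Z did, the ratio of the forward rates being 0.50, so a split kept at that value would have handed G 66.7 % of the D. But I expected the comparison to drift, for each D that G took used up one G, so the rate of that trap had to fall with [G]. G was the limiting reagent of that trap, its 3.00 mM standing below the 10 mM of D. The forward half-life of D by the first step, 2.0 s, was short against the 80 s of the run, so I took the chain to reach balance while G kept drawing on the free D. I therefore reckoned with the Q ceiling, the part of the charged D that the whole charge of G leaves for Q: 70.0 %. The reversible chain keeps some D and D.Z back, so I committed to Q below that ceiling and went no further.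

The forecast gave forward and back rates have come level, with 96 % of the D gone and Q at 64.6 %, holding that “G therefore takes its full 3 mM within seconds”.

The simulation gave forward and back rates have come level, with 96.0 % of the D gone and Q at 64.6 %. In this flask at 80.0 s, D.G stood at 30.0 % of the D charged and G at 0 %, so Q held 92.3 % of the ceiling. With G moved to 2.38 mM or 3.60 mM, Q shifted by 5 points. In the neighbour flask with 1.2 mM of G the ceiling was 88.0 %, and Q there stood at 78.7 %, which is 89.4 % of it.

The numbers of this flask are assumed, and the outcome is calculated.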